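The numbers in the tables were generated by integration on assumed constants; noise was put on by code.

Amounts first: Wednesday's flask and Sunday's flask both hold 70 mM of coupling partner and 0.28 mM of capture agent, and differ in starting material, 14 mM against 7 mM. You want Wednesday's flask at 25 h.

| setting | Wednesday's | Sunday's | flask |
|---|---|---|---|
| starting material | 14 mM | 7 mM | 14 mM |
| coupling partner | 70 mM | 70 mM | 70.0 mM |
| capture agent | 0.28 mM | 0.28 mM | 0.280 mM |
| remark | the very flask that is asked about, followed so far | run made earlier |  |
| time |  |  | 25 h |

| run | time / h | starting material / % | first product / % |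
|---|---|---|---|
| Wednesday's | 2.00 | 0.1 | 82.4 |
| Wednesday's | 4.00 | 1.0 | 68.1 |
| Wednesday's | 6.00 | 0 | 58.6 |
| Wednesday's | 8.00 | 0 | 49.6 |
| Wednesday's | 10.0 | 2.0 | 42.7 |
| Sunday's | 1.33 | 1.4 | 83.4 |
| Sunday's | 2.50 | 1.2 | 76.2 |
| Sunday's | 5.00 | 0 | 57.1 |
| Sunday's | 10.0 | 0 | 33.2 |
| Sunday's | 20.0 | 0.3 | 15.4 |

(readings scatter by 1 percentage point)

- the starting material standing at 25 h, as a percentage of the starting material charged
- the first product standing at 25 h, as a percentage of the starting material charged
- the bis adduct standing at 25 h, as a percentage of the starting material charged
- the tris adduct standing at 25 h, as a percentage of the starting material charged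

Starting material reads 0.1% at 2.00 h on Wednesday and 1.4% at 1.33 h on Sunday, with a scatter of 1 percentage point. I therefore treat that first step as complete and count the partner it leaves free, F: 56.0 mM on Wednesday, 63.0 mM on Sunday. I take first product to decay after that at the rate k·c(coupling partner)·c(first product), second order, with c(coupling partner) falling as the run goes on. I assume the unread bis adduct goes on quickly, so each first product lost takes 2 partners. The quantity to carry is the spare partner S, which is c(coupling partner) charged less 3 times c(starting material) charged: 28.0 mM on Wednesday, 49.0 mM on Sunday.

Integrating gives the fraction of first product as S/(F·exp(k·S·t) − 2·c(starting material)). Sunday's last reading, 15.4% at 20.0 h, gives k = 4.71 × 10⁻⁴ /M/s. On Wednesday's run at 10.0 h this gives 45.1% against a reading of 42.7%, so it runs high. At 25 h I reckon 18.0% for Wednesday's flask and 10.0% for Sunday's, near twice. Wednesday's first product lasts longer because its spare partner is smaller than Sunday's.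

The forecast, seeing “the partner is being depleted by later additions”, gives 0% starting material, 14% first product, below my figure, 27% bis adduct and 45% tris adduct.

The flask gives 0% starting material, 17.6% first product, 0.159% bis adduct and 33.1% tris adduct, crystals counted.

    starting material + coupling partner → first product (k = 0.0210 /M/s)
    coupling partner + first product → bis adduct (k = 5.20 × 10⁻⁴ /M/s)
    coupling partner + bis adduct → tris adduct (k = 0.0580 /M/s)
    coupling partner + tris adduct → tetra adduct (k = 0.00150 /M/s)
    crystals ⇌ tris adduct, rate k5*(cs5 - [tris adduct]) while solid is left; crystals form when [tris adduct] > cs5 (solubility = 1.40 mM, k = 0.0250 /s)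
    first product + capture agent → trapped intermediate (k = 0.00340 /M/s)

Forecast and flask part most on bis adduct, whose half-life by the step to tris adduct at 25.0 h is 0.12 h, short against 25 h. For Wednesday's flask the reckoning with a spare partner of 28.0 mM gave 18.0% first product. The neighbouring flask, charged with 120 mM of coupling partner, has a spare partner of 78.0 mM, and the same reckoning puts it at 2.72%. At 25 h that neighbour holds 2.60% first product.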